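The octahydroazulene is opened in its five-membered ring between the methylene C2 and the tertiary carbinol C3 (azulene numbering). C3 carries the hydroxyl and the isopropyl group, lies next to the ring-fusion methine C3a and is 1,3-related to the oxygen on C4, so it is the carbonyl carbon of an aldol-type isopropyl ketone, whereas C2 is an unactivated CH2. A samarium diiodide Barbier cyclization joins these two electrophilic carbons, closes the trans-fused cyclopentane and sets the C3 carbinol in one operation. Its precursor is a monocyclic cycloheptenyl acetate with a 2-bromoethyl arm on the quaternary carbon and a trans isobutyryl group, made by ring-closing metathesis and a conjugate addition–alkylation.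

Key step: step 12

Remark: bicyclic compounds carry azulene numbering; it is assumed that (S)-BINOL–titanium gives the (S)-hydroxy ester and (S)-Me-CBS the (1R)-alcohol, as the accepted models of these catalysts predict, and the antipodal catalyst is used if either sense proves reversed.

Step 1
Reactants: 1 ethyl glyoxylate; 2 2-methylpropene
Product: 3 ethyl (2S)-2-hydroxy-4-methylpent-4-enoate
Conditions: (S)-BINOL (10 mol %), TiCl2(OiPr)2 (10 mol %), 4 Å molecular sieves, CH2Cl2, −30 °C
Reagents that add atoms: none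
Why: Catalytic asymmetric glyoxylate–ene reaction, in which the BINOL–titanium Lewis acid exposes one aldehyde face to the 1,1-disubstituted alkene, so that the catalyst sets the carbinol centre (the later C4 of the azulene) as (S) and the methallyl unit needed for ring closure is formed at the same time.

Step 2
Reactants: 3 ethyl (2S)-2-hydroxy-4-methylpent-4-enoate
Product: 4 ethyl (2S)-2-[(tert-butyldimethylsilyl)oxy]-4-methylpent-4-enoate
Conditions: TBSCl, imidazole, DMF, 0 °C → rt
Reagents that add atoms: tert-butyldimethylsilyl chloride, CC(C)(C)[Si](C)(C)Cl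
Why: Imidazole-mediated silylation of the secondary alcohol masks the oxygen through the organometallic steps and provides the bulky group that later directs the conjugate addition, without touching the stereocentre.

Step 3
Reactants: 4 ethyl (2S)-2-[(tert-butyldimethylsilyl)oxy]-4-methylpent-4-enoate
Product: 5 (2S)-2-[(tert-butyldimethylsilyl)oxy]-4-methylpent-4-enal
Conditions: i-Bu2AlH (1.1 equiv), CH2Cl2, −78 °C; aqueous Rochelle salt
Reagents that add atoms: none
Why: Partial reduction of the ester by i-Bu2AlH at low temperature stops at the aluminium hemiacetal, which should give the α-silyloxy aldehyde on work-up without epimerisation if it is used at once.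

Step 4
Reactants: 5 (2S)-2-[(tert-butyldimethylsilyl)oxy]-4-methylpent-4-enal; 6 methyl 2-[bis(2,2,2-trifluoroethoxy)phosphoryl]propanoate
Product: 7 methyl (2Z,4S)-4-[(tert-butyldimethylsilyl)oxy]-2,6-dimethylhepta-2,6-dienoate
Conditions: 6, KN(SiMe3)2, 18-crown-6, THF, −78 °C; then 5
Reagents that add atoms: none
Why: Still–Gennari olefination, in which the electron-poor trifluoroethyl phosphonate under dissociating conditions gives the (Z)-trisubstituted enoate kinetically, placing the ester carbon and the carbinol carbon cis as the later seven-membered ring requires.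

Step 5
Reactants: 7 methyl (2Z,4S)-4-[(tert-butyldimethylsilyl)oxy]-2,6-dimethylhepta-2,6-dienoate
Product: 8 (2Z,4S)-4-[(tert-butyldimethylsilyl)oxy]-N-methoxy-N,2,6-trimethylhepta-2,6-dienamide
Conditions: MeNH(OMe)·HCl, i-PrMgCl, THF, −20 → 0 °C
Reagents that add atoms: N,O-dimethylhydroxylamine hydrochloride, CNOC.Cl
Why: Aminolysis of the ester by the magnesium amide of N,O-dimethylhydroxylamine (Weinreb amide formation) is not expected to isomerise the (Z)-alkene.

Step 6
Reactants: 8 (2Z,4S)-4-[(tert-butyldimethylsilyl)oxy]-N-methoxy-N,2,6-trimethylhepta-2,6-dienamide; 9 vinylmagnesium bromide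
Product: 10 (4Z,6S)-6-[(tert-butyldimethylsilyl)oxy]-4,8-dimethylnona-1,4,8-trien-3-one
Conditions: CH2=CHMgBr, THF, −20 → 0 °C; inverse quench into cold aqueous KHSO4
Reagents that add atoms: none
Why: Grignard addition to a Weinreb amide stops at the chelated tetrahedral intermediate, so that a single vinyl group is delivered and the cross-conjugated trienone is released only on cold acidic work-up.

Step 7
Reactants: 10 (4Z,6S)-6-[(tert-butyldimethylsilyl)oxy]-4,8-dimethylnona-1,4,8-trien-3-one
Product: 11 (4S)-4-[(tert-butyldimethylsilyl)oxy]-2,6-dimethylcyclohepta-2,6-dien-1-one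
Conditions: second-generation Grubbs catalyst RuCl2(=CHPh)(H2IMes)(PCy3) (10 mol %), toluene (0.002 M), 80 °C
Reagents that add atoms: none
Why: Ring-closing metathesis between the vinyl ketone and the 1,1-disubstituted alkene, helped by the (Z)-alkene that holds both termini on the same side, should close the seven-membered ring with loss of ethene and form the trisubstituted enone double bond.

Step 8
Reactants: 11 (4S)-4-[(tert-butyldimethylsilyl)oxy]-2,6-dimethylcyclohepta-2,6-dien-1-one; 12 2-bromo-3-methylbut-1-ene; 13 2-bromoethyl trifluoromethanesulfonate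
Product: 15 (5S,6S,7S)-7-(2-bromoethyl)-5-[(tert-butyldimethylsilyl)oxy]-3,7-dimethyl-6-(3-methylbut-1-en-2-yl)cyclohept-2-en-1-one, via lithium enolate 14 (not isolated)
Conditions: 12 (2.2 equiv), t-BuLi (4.4 equiv), Et2O, −78 °C; CuI (1.1 equiv), −40 °C; 11, −78 °C; then 13 (3 equiv), THF, −78 → −20 °C
Reagents that add atoms: none
Why: Tandem conjugate addition–enolate alkylation, in which the Gilman cuprate made from 12 adds 1,4 to the enone terminus that bears hydrogen (not to the methyl-substituted one) anti to the neighbouring silyloxy group, and the enolate is C-alkylated by the primary triflate anti to the new alkenyl group, which should set the two adjacent stereocentres with the methyl of the quaternary carbon cis to the alkenyl group.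

Step 9
Reactants: 15 (5S,6S,7S)-7-(2-bromoethyl)-5-[(tert-butyldimethylsilyl)oxy]-3,7-dimethyl-6-(3-methylbut-1-en-2-yl)cyclohept-2-en-1-one
Product: 16 (5S,6S,7S)-7-(2-bromoethyl)-5-[(tert-butyldimethylsilyl)oxy]-3,7-dimethyl-6-(2-methylpropanoyl)cyclohept-2-en-1-one
Conditions: O3, CH2Cl2, −78 °C (Sudan Red 7B end point); PPh3, −78 °C → rt
Reagents that add atoms: ozone, [O-][O+]=O
Why: Ozonolysis, selective because the isolated 1,1-disubstituted alkene is far more electron-rich than the enone double bond, unmasks the isopropyl ketone, and the α-stereocentre keeps its thermodynamically preferred configuration (acyl trans to the silyloxy group).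

Step 10
Reactants: 16 (5S,6S,7S)-7-(2-bromoethyl)-5-[(tert-butyldimethylsilyl)oxy]-3,7-dimethyl-6-(2-methylpropanoyl)cyclohept-2-en-1-one
Product: 17 (1R,5S,6S,7S)-7-(2-bromoethyl)-5-[(tert-butyldimethylsilyl)oxy]-3,7-dimethyl-6-(2-methylpropanoyl)cyclohept-2-en-1-ol
Conditions: (S)-Me-CBS oxazaborolidine (20 mol %), catecholborane, toluene, −78 °C; the product is acetylated without storage
Reagents that add atoms: none
Why: Corey–Bakshi–Shibata reduction, in which the oxazaborolidine distinguishes the quaternary flank of the ring carbonyl (large) from the vinylic flank (small) and delivers hydride to the face syn to the ring methyl, should give the (1R) allylic alcohol with the hydroxyl cis to the bromoethyl arm, while the doubly α-branched isopropyl ketone is too hindered to react.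

Step 11
Reactants: 17 (1R,5S,6S,7S)-7-(2-bromoethyl)-5-[(tert-butyldimethylsilyl)oxy]-3,7-dimethyl-6-(2-methylpropanoyl)cyclohept-2-en-1-ol
Product: 18 (1R,5S,6S,7S)-7-(2-bromoethyl)-5-[(tert-butyldimethylsilyl)oxy]-3,7-dimethyl-6-(2-methylpropanoyl)cyclohept-2-en-1-yl acetate
Conditions: Ac2O, Et3N, DMAP (cat.), CH2Cl2, 0 °C
Reagents that add atoms: acetic anhydride, CC(=O)OC(C)=O
Why: DMAP-catalysed acetylation of the secondary allylic alcohol installs the acetate of the target and removes the free hydroxyl that could displace the neighbouring bromide or quench an organometallic.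

Step 12
Reactants: 18 (1R,5S,6S,7S)-7-(2-bromoethyl)-5-[(tert-butyldimethylsilyl)oxy]-3,7-dimethyl-6-(2-methylpropanoyl)cyclohept-2-en-1-yl acetate
Product: 19 (3R,3aS,4S,8R,8aS)-4-[(tert-butyldimethylsilyl)oxy]-3-hydroxy-6,8a-dimethyl-3-(propan-2-yl)-1,2,3,3a,4,5,8,8a-octahydroazulen-8-yl acetate
Conditions: SmI2 (3 equiv), HMPA (12 equiv), THF, 0 °C, slow addition of 18; aqueous NH4Cl
Reagents that add atoms: none
Why: Electron transfer from SmI2–HMPA to the C–Br bond gives the primary radical and then the alkylsamarium (trivalent samarium), which adds to the neighbouring isopropyl ketone, so that two carbons that are both electrophilic in 18 (C–Br and C=O) are joined reductively; radical–ketyl coupling would lead to the same product. The closest known reaction type is the intramolecular samarium Barbier cyclization of ω-halo ketones to cyclopentanols. The cyclopentane closes in a 5-exo-trig mode on the carbonyl carbon, and it is trans-fused because the bromoethyl arm and the isobutyryl group were already placed trans on the cycloheptene in step 8. The one new stereocentre, the carbinol C3, is controlled by the adjacent ring-fusion methine C3a: in the samarium chelate between the ketone oxygen and the C4 silyl ether oxygen the isopropyl group lies next to the small C3a–H and away from the angular methyl on C8a, so that the hydroxyl should end cis to that methyl (3R). The step needs chemoselectivity for the halide and the ketone over the allylic acetate, the silyl ether and the ring alkene; this is secured by the much faster reduction of C–Br under HMPA activation, by the five-membered transition state to the ketone being favoured over a six-membered attack on the acetate, and by a high SmI2 concentration that reduces the primary radical before it can add to the ring double bond.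

Step 13
Reactants: 19 (3R,3aS,4S,8R,8aS)-4-[(tert-butyldimethylsilyl)oxy]-3-hydroxy-6,8a-dimethyl-3-(propan-2-yl)-1,2,3,3a,4,5,8,8a-octahydroazulen-8-yl acetate
Product: 20 (3R,3aS,4S,8R,8aS)-3,4-dihydroxy-6,8a-dimethyl-3-(propan-2-yl)-1,2,3,3a,4,5,8,8a-octahydroazulen-8-yl acetate
Conditions: Bu4NF, AcOH, THF, 0 °C → rt
Reagents that add atoms: none
Why: Fluoride cleavage of the secondary silyl ether, buffered with acetic acid so that the acetate is neither hydrolysed nor transferred, should free the secondary hydroxyl.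

Step 14
Reactants: 20 (3R,3aS,4S,8R,8aS)-3,4-dihydroxy-6,8a-dimethyl-3-(propan-2-yl)-1,2,3,3a,4,5,8,8a-octahydroazulen-8-yl acetate; 21 4-methoxybenzoyl chloride
Product: 22 (3R,3aS,4S,8R,8aS)-8-(acetyloxy)-3-hydroxy-6,8a-dimethyl-3-(propan-2-yl)-1,2,3,3a,4,5,8,8a-octahydroazulen-4-yl 4-methoxybenzoate
Conditions: 21, Et3N, DMAP, CH2Cl2, 0 °C → rt
Reagents that add atoms: none
Why: DMAP-catalysed acyl transfer from the acid chloride should esterify the secondary hydroxyl only, since the tertiary carbinol is too hindered, and gives the target.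

Compound list
1 | ethyl glyoxylate (ethyl 2-oxoacetate) | CCOC(=O)C=O | starting material
2 | 2-methylpropene (isobutene) | CC(C)=C | starting material
3 | ethyl (2S)-2-hydroxy-4-methylpent-4-enoate | CCOC(=O)[C@@H](O)CC(C)=C | intermediate
4 | ethyl (2S)-2-[(tert-butyldimethylsilyl)oxy]-4-methylpent-4-enoate | CCOC(=O)[C@@H](O[Si](C)(C)C(C)(C)C)CC(C)=C | intermediate
5 | (2S)-2-[(tert-butyldimethylsilyl)oxy]-4-methylpent-4-enal | O=C[C@@H](O[Si](C)(C)C(C)(C)C)CC(C)=C | intermediate
6 | methyl 2-[bis(2,2,2-trifluoroethoxy)phosphoryl]propanoate | COC(=O)C(C)P(=O)(OCC(F)(F)F)OCC(F)(F)F | starting material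
7 | methyl (2Z,4S)-4-[(tert-butyldimethylsilyl)oxy]-2,6-dimethylhepta-2,6-dienoate | COC(=O)/C(C)=C\[C@@H](O[Si](C)(C)C(C)(C)C)CC(C)=C | intermediate
8 | (2Z,4S)-4-[(tert-butyldimethylsilyl)oxy]-N-methoxy-N,2,6-trimethylhepta-2,6-dienamide | CON(C)C(=O)/C(C)=C\[C@@H](O[Si](C)(C)C(C)(C)C)CC(C)=C | intermediate
9 | vinylmagnesium bromide | C=C[Mg]Br | starting material
10 | (4Z,6S)-6-[(tert-butyldimethylsilyl)oxy]-4,8-dimethylnona-1,4,8-trien-3-one | C=CC(=O)/C(C)=C\[C@@H](O[Si](C)(C)C(C)(C)C)CC(C)=C | intermediate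
11 | (4S)-4-[(tert-butyldimethylsilyl)oxy]-2,6-dimethylcyclohepta-2,6-dien-1-one | CC(C)(C)[Si](C)(C)O[C@H]1CC(C)=CC(=O)C(C)=C1 | intermediate
12 | 2-bromo-3-methylbut-1-ene | C=C(Br)C(C)C | starting material
13 | 2-bromoethyl trifluoromethanesulfonate | BrCCOS(=O)(=O)C(F)(F)F | starting material
14 | lithium (3S,4S)-4-[(tert-butyldimethylsilyl)oxy]-2,6-dimethyl-3-(3-methylbut-1-en-2-yl)cyclohepta-1,6-dien-1-olate (lithium enolate) | CC(C)(C)[Si](C)(C)O[C@H]1CC(C)=CC([O-])=C(C)[C@@H]1C(=C)C(C)C.[Li+] | intermediate (not isolated)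
15 | (5S,6S,7S)-7-(2-bromoethyl)-5-[(tert-butyldimethylsilyl)oxy]-3,7-dimethyl-6-(3-methylbut-1-en-2-yl)cyclohept-2-en-1-one | CC(C)(C)[Si](C)(C)O[C@H]1CC(C)=CC(=O)[C@@](C)(CCBr)[C@@H]1C(=C)C(C)C | intermediate
16 | (5S,6S,7S)-7-(2-bromoethyl)-5-[(tert-butyldimethylsilyl)oxy]-3,7-dimethyl-6-(2-methylpropanoyl)cyclohept-2-en-1-one | CC(C)(C)[Si](C)(C)O[C@H]1CC(C)=CC(=O)[C@@](C)(CCBr)[C@@H]1C(=O)C(C)C | intermediate
17 | (1R,5S,6S,7S)-7-(2-bromoethyl)-5-[(tert-butyldimethylsilyl)oxy]-3,7-dimethyl-6-(2-methylpropanoyl)cyclohept-2-en-1-ol | CC(C)(C)[Si](C)(C)O[C@H]1CC(C)=C[C@@H](O)[C@@](C)(CCBr)[C@@H]1C(=O)C(C)C | intermediate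
18 | (1R,5S,6S,7S)-7-(2-bromoethyl)-5-[(tert-butyldimethylsilyl)oxy]-3,7-dimethyl-6-(2-methylpropanoyl)cyclohept-2-en-1-yl acetate | CC(C)(C)[Si](C)(C)O[C@H]1CC(C)=C[C@@H](OC(C)=O)[C@@](C)(CCBr)[C@@H]1C(=O)C(C)C | intermediate
19 | (3R,3aS,4S,8R,8aS)-4-[(tert-butyldimethylsilyl)oxy]-3-hydroxy-6,8a-dimethyl-3-(propan-2-yl)-1,2,3,3a,4,5,8,8a-octahydroazulen-8-yl acetate | CC(C)(C)[Si](C)(C)O[C@H]1CC(C)=C[C@@H](OC(C)=O)[C@@]2(C)CC[C@@](O)(C(C)C)[C@H]12 | intermediate
20 | (3R,3aS,4S,8R,8aS)-3,4-dihydroxy-6,8a-dimethyl-3-(propan-2-yl)-1,2,3,3a,4,5,8,8a-octahydroazulen-8-yl acetate | O[C@H]1CC(C)=C[C@@H](OC(C)=O)[C@@]2(C)CC[C@@](O)(C(C)C)[C@H]12 | intermediate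
21 | 4-methoxybenzoyl chloride | COc1ccc(cc1)C(Cl)=O | starting material
22 | (3R,3aS,4S,8R,8aS)-8-(acetyloxy)-3-hydroxy-6,8a-dimethyl-3-(propan-2-yl)-1,2,3,3a,4,5,8,8a-octahydroazulen-4-yl 4-methoxybenzoate | COc1ccc(C(=O)O[C@H]2CC(C)=C[C@@H](OC(C)=O)[C@@]3(C)CC[C@@](O)(C(C)C)[C@H]23)cc1 | target

Total step count: 14
Longest linear sequence: 14 steps (from 1 and 2 to 22)

Steps most likely to fail

Step 8. The hindered, copper-associated enolate may be alkylated on oxygen or not at all by the triflate, and proton transfer may start loss of silanol toward a tropone. The fallback sets out from 11 and separates the two bond formations. The cuprate addition is run with Me3SiCl so that the enolate is trapped as the silyl enol ether (3S,4S)-4-[(tert-butyldimethylsilyl)oxy]-2,6-dimethyl-3-(3-methylbut-1-en-2-yl)-1-[(trimethylsilyl)oxy]cyclohepta-1,6-diene F1. MeLi in THF then regenerates a copper-free lithium enolate, which is alkylated with the more reliable allyl iodide to give (5S,6S,7S)-5-[(tert-butyldimethylsilyl)oxy]-3,7-dimethyl-6-(3-methylbut-1-en-2-yl)-7-(prop-2-en-1-yl)cyclohept-2-en-1-one F2. Ozonolysis (O3, then PPh3) cleaves both terminal alkenes and spares the enone, giving (5S,6S,7S)-5-[(tert-butyldimethylsilyl)oxy]-3,7-dimethyl-6-(2-methylpropanoyl)-7-(2-oxoethyl)cyclohept-2-en-1-one F3. NaBH(OAc)3 should reduce only the aldehyde to (5S,6S,7S)-5-[(tert-butyldimethylsilyl)oxy]-7-(2-hydroxyethyl)-3,7-dimethyl-6-(2-methylpropanoyl)cyclohept-2-en-1-one F4, and Appel bromination (CBr4, PPh3) returns to the route at 16.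

Step 12. The primary radical may add 5-exo to the ring double bond or abstract hydrogen before the ketone is captured. The fallback sets out from 18 and replaces the halide–ketone coupling by a ketyl pinacol coupling followed by deoxygenation. Oxidation of the bromide with Me3NO in DMSO (Kornblum type) gives (1R,5S,6S,7S)-5-[(tert-butyldimethylsilyl)oxy]-3,7-dimethyl-6-(2-methylpropanoyl)-7-(2-oxoethyl)cyclohept-2-en-1-yl acetate F5. SmI2 in THF at −78 °C without HMPA, conditions under which ketyl addition to the unactivated ring alkene should not compete, closes the ring to the cis-diol (2S,3R,3aS,4S,8R,8aS)-4-[(tert-butyldimethylsilyl)oxy]-2,3-dihydroxy-6,8a-dimethyl-3-(propan-2-yl)-1,2,3,3a,4,5,8,8a-octahydroazulen-8-yl acetate F6. 4-Methylbenzoyl chloride with pyridine and DMAP acylates only the secondary hydroxyl, giving (2S,3R,3aS,4S,8R,8aS)-8-(acetyloxy)-4-[(tert-butyldimethylsilyl)oxy]-3-hydroxy-6,8a-dimethyl-3-(propan-2-yl)-1,2,3,3a,4,5,8,8a-octahydroazulen-2-yl 4-methylbenzoate F7. Markó–Lam deoxygenation of this toluate (SmI2, HMPA, THF) removes the extra oxygen and returns to the route at 19.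

Step 10. Hydride may be delivered to the wrong face if substrate bias overrides the catalyst, the isobutyryl ketone may be reduced as well, or the new hydroxyl may displace the bromide to form a cyclic ether. The fallback sets out from 16 and corrects the configuration by inversion instead of facial control. Substrate-controlled Luche reduction (NaBH4, CeCl3, MeOH, −78 °C) is used, and if it gives the epimeric alcohol (1S,5S,6S,7S)-7-(2-bromoethyl)-5-[(tert-butyldimethylsilyl)oxy]-3,7-dimethyl-6-(2-methylpropanoyl)cyclohept-2-en-1-ol F8, whose hydroxyl is trans to the bromoethyl arm and cannot cyclise, Mitsunobu esterification with acetic acid (PPh3, DIAD) inverts the carbinol and returns to the route directly at 18.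

Further compounds
F1 | step 8 | (3S,4S)-4-[(tert-butyldimethylsilyl)oxy]-2,6-dimethyl-3-(3-methylbut-1-en-2-yl)-1-[(trimethylsilyl)oxy]cyclohepta-1,6-diene | CC(C)(C)[Si](C)(C)O[C@H]1CC(C)=CC(O[Si](C)(C)C)=C(C)[C@@H]1C(=C)C(C)C
F2 | step 8 | (5S,6S,7S)-5-[(tert-butyldimethylsilyl)oxy]-3,7-dimethyl-6-(3-methylbut-1-en-2-yl)-7-(prop-2-en-1-yl)cyclohept-2-en-1-one | CC(C)(C)[Si](C)(C)O[C@H]1CC(C)=CC(=O)[C@@](C)(CC=C)[C@@H]1C(=C)C(C)C
F3 | step 8 | (5S,6S,7S)-5-[(tert-butyldimethylsilyl)oxy]-3,7-dimethyl-6-(2-methylpropanoyl)-7-(2-oxoethyl)cyclohept-2-en-1-one | CC(C)(C)[Si](C)(C)O[C@H]1CC(C)=CC(=O)[C@@](C)(CC=O)[C@@H]1C(=O)C(C)C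
F4 | step 8 | (5S,6S,7S)-5-[(tert-butyldimethylsilyl)oxy]-7-(2-hydroxyethyl)-3,7-dimethyl-6-(2-methylpropanoyl)cyclohept-2-en-1-one | CC(C)(C)[Si](C)(C)O[C@H]1CC(C)=CC(=O)[C@@](C)(CCO)[C@@H]1C(=O)C(C)C
F5 | step 12 | (1R,5S,6S,7S)-5-[(tert-butyldimethylsilyl)oxy]-3,7-dimethyl-6-(2-methylpropanoyl)-7-(2-oxoethyl)cyclohept-2-en-1-yl acetate | CC(C)(C)[Si](C)(C)O[C@H]1CC(C)=C[C@@H](OC(C)=O)[C@@](C)(CC=O)[C@@H]1C(=O)C(C)C
F6 | step 12 | (2S,3R,3aS,4S,8R,8aS)-4-[(tert-butyldimethylsilyl)oxy]-2,3-dihydroxy-6,8a-dimethyl-3-(propan-2-yl)-1,2,3,3a,4,5,8,8a-octahydroazulen-8-yl acetate | CC(C)(C)[Si](C)(C)O[C@H]1CC(C)=C[C@@H](OC(C)=O)[C@@]2(C)C[C@H](O)[C@@](O)(C(C)C)[C@H]12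
F7 | step 12 | (2S,3R,3aS,4S,8R,8aS)-8-(acetyloxy)-4-[(tert-butyldimethylsilyl)oxy]-3-hydroxy-6,8a-dimethyl-3-(propan-2-yl)-1,2,3,3a,4,5,8,8a-octahydroazulen-2-yl 4-methylbenzoate | CC(C)(C)[Si](C)(C)O[C@H]1CC(C)=C[C@@H](OC(C)=O)[C@@]2(C)C[C@H](OC(=O)c3ccc(C)cc3)[C@@](O)(C(C)C)[C@H]12
F8 | step 10 | (1S,5S,6S,7S)-7-(2-bromoethyl)-5-[(tert-butyldimethylsilyl)oxy]-3,7-dimethyl-6-(2-methylpropanoyl)cyclohept-2-en-1-ol | CC(C)(C)[Si](C)(C)O[C@H]1CC(C)=C[C@H](O)[C@@](C)(CCBr)[C@@H]1C(=O)C(C)C
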